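**Remark.** The target SMILES encodes the (2R,5R) isomer, which is the 2,5-cis oxane. Ring numbering used below: O1, C2 (bears the acrylic acid), C3, C4, C5 (bears the side chain), C6. Farnesyl bromide is taken as the (2E,6E) isomer.

The oxane ring is taken apart at the two C–C bonds next to its oxygen-bearing carbons, C2–C3 and C5–C6. Both are closed in one flask from an acyclic allylic ester: an Ireland–Claisen rearrangement joins the glycolate carbon C2 to a silicon-bearing C3, then the methoxymethyl group on O1 is ionised and its CH2 (C6) is captured by the allylsilane terminus C5. The step exploits that C2 is an α-oxy carboxyl carbon and C6 an acetal CH2 on the same ring oxygen, and that C2 and C5 sit 1,4 across the ring, so one carbinol centre, relayed through silicon, fixes the 2,5-cis ring. The triene chain is carried through from farnesyl bromide.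

Key step: step 8

## Route

Step 1
Reactants: 1 (2E,6E)-farnesyl bromide; 2 N-methoxy-N-methylacetamide
Product: 3 (4E,8E)-N-methoxy-N,5,9,13-tetramethyltetradeca-4,8,12-trienamide
Conditions: LiN(iPr)2, THF, −78 °C; then 1, −78 → −20 °C
Reagents that add atoms: none
Why: The kinetic lithium enolate of the Weinreb acetamide should be alkylated in an SN2 reaction at the primary allylic bromide, which leaves the E-trisubstituted alkenes untouched (enolate alkylation).

Step 2
Reactants: 3 Weinreb amide; 4 ethynyltrimethylsilane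
Product: 5 (6E,10E)-7,11,15-trimethyl-1-(trimethylsilyl)hexadeca-6,10,14-trien-1-yn-3-one
Conditions: n-BuLi, THF, −78 °C; then 3, −78 → 0 °C; aq. NH4Cl
Reagents that add atoms: none
Why: The lithium acetylide should add once to the Weinreb amide through the chelated tetrahedral intermediate, which collapses to the ynone only on work-up (Weinreb ketone synthesis).

Step 3
Reactants: 5 ynone
Product: 6 (3R,6E,10E)-7,11,15-trimethyl-1-(trimethylsilyl)hexadeca-6,10,14-trien-1-yn-3-ol
Conditions: RuCl[(R,R)-TsDPEN](p-cymene) (cat.), 2-propanol, rt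
Reagents that add atoms: none
Why: Noyori asymmetric transfer hydrogenation of the conjugated ynone, in which the alkynyl group takes the place of the aryl group of aryl ketones, should deliver the (R)-carbinol with the (R,R) ligand and leave the alkyne and the alkenes unreduced.

Step 4
Reactants: 6 (R)-propargylic alcohol
Product: 7 (1Z,3R,6E,10E)-7,11,15-trimethyl-1-(trimethylsilyl)hexadeca-1,6,10,14-tetraen-3-ol
Conditions: H2 (1 atm), Pd/CaCO3 poisoned with Pb(OAc)2 (Lindlar catalyst), quinoline, hexane/EtOAc, rt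
Reagents that add atoms: none
Why: cis-Semihydrogenation of the silyl alkyne should give the (Z)-vinylsilane, and the poisoned catalyst should not touch the trisubstituted alkenes or the carbinol centre.

Step 5
Reactants: 8 methyl glycolate
Product: 9 methyl 2-(methoxymethoxy)acetate
Conditions: MeOCH2Cl, iPr2NEt, CH2Cl2, 0 °C → rt
Reagents that add atoms: chloromethyl methyl ether, COCCl
Why: O-Alkylation of the hydroxyl group by the chloromethyl ether (MOM ether formation) places the future C6 on the future ring oxygen as an acetal carbon.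

Step 6
Reactants: 9 methyl 2-(methoxymethoxy)acetate
Product: 10 2-(methoxymethoxy)acetic acid
Conditions: LiOH, THF/H2O, 0 °C → rt; then 1 M HCl to pH 3 at 0 °C
Reagents that add atoms: lithium hydroxide, [Li+].[OH-]
Why: Saponification of the methyl ester should proceed without loss of the base-stable MOM acetal, which also survives the brief cold acidification.

Step 7
Reactants: 7 (R,Z)-allylic alcohol; 10 2-(methoxymethoxy)acetic acid
Product: 11 (1Z,3R,6E,10E)-7,11,15-trimethyl-1-(trimethylsilyl)hexadeca-1,6,10,14-tetraen-3-yl 2-(methoxymethoxy)acetate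
Conditions: N,N'-dicyclohexylcarbodiimide, 4-(dimethylamino)pyridine (cat.), CH2Cl2, 0 °C → rt
Reagents that add atoms: none
Why: Steglich esterification forms the acyl–oxygen bond, so the carbinol configuration and the Z-vinylsilane are retained.

Step 8
Reactants: 11 allylic 2-(methoxymethoxy)acetate
Product: 15 (2R,5R)-5-[(3E,7E)-4,8,12-trimethyltrideca-3,7,11-trien-1-yl]-5,6-dihydro-2H-pyran-2-carboxylic acid, via silyl ketene acetal 12 (not isolated), via allylsilane silyl ester 13 (not isolated), via dihydropyran silyl ester 14 (not isolated)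
Conditions: LiN(SiMe3)2, THF, −78 °C; Me3SiCl, −78 °C → rt; volatiles removed; CH2Cl2, Me3SiOTf, 2,6-di-tert-butyl-4-methylpyridine, −78 → −30 °C; aqueous work-up at pH 3
Reagents that add atoms: none
Why: Chelation of lithium between the enolate oxygen and the methoxymethoxy oxygen fixes the (Z)-ketene acetal 12, whose chair [3,3] shift (Ireland–Claisen) forms C2–C3 with the alkoxy group equatorial and the SiMe3 of the (Z)-vinylsilane axial, which should give the anti C2/C3 pair 13 and an (E)-C4=C5 alkene; Me3SiOTf then removes the terminal methoxy group of the acetal, and the O1=C6H2 oxocarbenium ion is attacked by the allylsilane terminus C5 anti to the C3–Si bond, forming C5–C6 and releasing silicon as Me3SiOMe. The closest known reactions are the Ireland–Claisen rearrangement of α-alkoxyacetates of γ-silyl allylic alcohols and the oxocarbenium–allylsilane (Hosomi–Sakurai type) annulation of β-alkoxy allylsilanes to 5,6-dihydro-2H-pyrans. The oxane ring closes in a 6-endo-trig mode through a chair-like transition state in which the C3–Si bond is pseudo-axial. C2 is set by chirality transfer from the carbinol carbon through the chair Claisen transition state, and C5 is set by the anti SE2′ course together with the E geometry of C4=C5, so that the anti silane should lead to the 2,5-cis ring with the (2R,5R) configuration. The step needs anti over syn selectivity in the rearrangement, which the Z geometry of the vinylsilane and the chelated enolate secure; ionisation at the more basic terminal acetal oxygen and not at O1, which sits on the electron-poor carboxyl-substituted carbon; and ring closure ahead of any reaction of the trisubstituted alkenes, which the six-membered reach of the activated allylsilane, the low temperature and the hindered pyridine base secure.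

Step 9
Reactants: 15 dihydropyran acid
Product: 16 (2R,5R)-5-[(3E,7E)-4,8,12-trimethyltrideca-3,7,11-trien-1-yl]oxane-2-carboxylic acid
Conditions: H2 (1 atm), RhCl(PPh3)3 (5 mol %), benzene/EtOH, rt
Reagents that add atoms: none
Why: Homogeneous hydrogenation with RhCl(PPh3)3 should saturate the cis-disubstituted ring alkene much faster than the three trisubstituted side-chain alkenes, and no stereocentre is touched.

Step 10
Reactants: 16 oxane acid
Product: 17 1-{(2R,5R)-5-[(3E,7E)-4,8,12-trimethyltrideca-3,7,11-trien-1-yl]oxan-2-yl}ethan-1-one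
Conditions: MeLi (3 equiv), THF, −78 → 0 °C; then poured into cold 1 M HCl
Reagents that add atoms: methyllithium, [Li]C
Why: Addition of methyllithium to the lithium carboxylate gives a stable geminal dialkoxide, chelated by O1, that releases the methyl ketone only on acidic quench, so over-addition and epimerisation at C2 should be avoided.

Step 11
Reactants: 17 methyl ketone
Product: 18 1-{(2R,5R)-5-[(3E,7E)-4,8,12-trimethyltrideca-3,7,11-trien-1-yl]oxan-2-yl}ethenyl trifluoromethanesulfonate
Conditions: KN(SiMe3)2, THF, −78 °C; N-(5-chloropyridin-2-yl)-N-(trifluoromethylsulfonyl)trifluoromethanesulfonamide (Comins' reagent), −78 °C; aq. NH4Cl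
Reagents that add atoms: Comins' reagent, O=S(=O)(N(c1ccc(Cl)cn1)S(=O)(=O)C(F)(F)F)C(F)(F)F
Why: The hindered base should remove a proton from the unhindered methyl group under kinetic control, and the fast triflyl transfer at −78 °C should trap this enolate before it equilibrates toward C2.

Step 12
Reactants: 18 enol triflate
Product: 19 rhopaloic acid B, 2-{(2R,5R)-5-[(3E,7E)-4,8,12-trimethyltrideca-3,7,11-trien-1-yl]oxan-2-yl}prop-2-enoic acid
Conditions: CO (1 atm), Pd(OAc)2 (5 mol %), 1,3-bis(diphenylphosphino)propane, KOAc, DMF/H2O, 60 °C; then dilute HCl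
Reagents that add atoms: carbon monoxide, [C-]#[O+]; water, O
Why: Oxidative addition of zerovalent palladium to the vinyl triflate, CO insertion and hydrolysis of the acyl palladium species (hydroxycarbonylation) should give the α-substituted acrylic acid directly without touching C2 or the triene.

## Compound list

1 | (2E,6E)-farnesyl bromide | BrC/C=C(\C)CC/C=C(\C)CCC=C(C)C | starting material
2 | N-methoxy-N-methylacetamide | CON(C)C(C)=O | starting material
3 | (4E,8E)-N-methoxy-N,5,9,13-tetramethyltetradeca-4,8,12-trienamide | CON(C)C(=O)CC/C=C(\C)CC/C=C(\C)CCC=C(C)C | intermediate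
4 | ethynyltrimethylsilane | C#C[Si](C)(C)C | starting material
5 | (6E,10E)-7,11,15-trimethyl-1-(trimethylsilyl)hexadeca-6,10,14-trien-1-yn-3-one | C[Si](C)(C)C#CC(=O)CC/C=C(\C)CC/C=C(\C)CCC=C(C)C | intermediate
6 | (3R,6E,10E)-7,11,15-trimethyl-1-(trimethylsilyl)hexadeca-6,10,14-trien-1-yn-3-ol | C[Si](C)(C)C#C[C@H](O)CC/C=C(\C)CC/C=C(\C)CCC=C(C)C | intermediate
7 | (1Z,3R,6E,10E)-7,11,15-trimethyl-1-(trimethylsilyl)hexadeca-1,6,10,14-tetraen-3-ol | C[Si](C)(C)/C=C\[C@H](O)CC/C=C(\C)CC/C=C(\C)CCC=C(C)C | intermediate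
8 | methyl glycolate | COC(=O)CO | starting material
9 | methyl 2-(methoxymethoxy)acetate | COCOCC(=O)OC | intermediate
10 | 2-(methoxymethoxy)acetic acid | COCOCC(=O)O | intermediate
11 | (1Z,3R,6E,10E)-7,11,15-trimethyl-1-(trimethylsilyl)hexadeca-1,6,10,14-tetraen-3-yl 2-(methoxymethoxy)acetate | COCOCC(=O)O[C@@H](/C=C\[Si](C)(C)C)CC/C=C(\C)CC/C=C(\C)CCC=C(C)C | intermediate
12 | (Z)-O-trimethylsilyl ketene acetal of 11 (OSiMe3 cis to the methoxymethoxy group) | COCO/C=C(\O[Si](C)(C)C)O[C@@H](/C=C\[Si](C)(C)C)CC/C=C(\C)CC/C=C(\C)CCC=C(C)C | intermediate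
13 | trimethylsilyl (2S,3R,4E,8E,12E)-2-(methoxymethoxy)-9,13,17-trimethyl-3-(trimethylsilyl)octadeca-4,8,12,16-tetraenoate (anti C2/C3) | C[Si](C)(C)OC(=O)[C@H](OCOC)[C@H]([Si](C)(C)C)/C=C/CC/C=C(\C)CC/C=C(\C)CCC=C(C)C | intermediate
14 | trimethylsilyl (2R,5R)-5-[(3E,7E)-4,8,12-trimethyltrideca-3,7,11-trien-1-yl]-5,6-dihydro-2H-pyran-2-carboxylate | C[Si](C)(C)OC(=O)[C@H]1C=C[C@@H](CC/C=C(\C)CC/C=C(\C)CCC=C(C)C)CO1 | intermediate
15 | (2R,5R)-5-[(3E,7E)-4,8,12-trimethyltrideca-3,7,11-trien-1-yl]-5,6-dihydro-2H-pyran-2-carboxylic acid | OC(=O)[C@H]1C=C[C@@H](CC/C=C(\C)CC/C=C(\C)CCC=C(C)C)CO1 | intermediate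
16 | (2R,5R)-5-[(3E,7E)-4,8,12-trimethyltrideca-3,7,11-trien-1-yl]oxane-2-carboxylic acid | OC(=O)[C@H]1CC[C@@H](CC/C=C(\C)CC/C=C(\C)CCC=C(C)C)CO1 | intermediate
17 | 1-{(2R,5R)-5-[(3E,7E)-4,8,12-trimethyltrideca-3,7,11-trien-1-yl]oxan-2-yl}ethan-1-one | CC(=O)[C@H]1CC[C@@H](CC/C=C(\C)CC/C=C(\C)CCC=C(C)C)CO1 | intermediate
18 | 1-{(2R,5R)-5-[(3E,7E)-4,8,12-trimethyltrideca-3,7,11-trien-1-yl]oxan-2-yl}ethenyl trifluoromethanesulfonate | C=C(OS(=O)(=O)C(F)(F)F)[C@H]1CC[C@@H](CC/C=C(\C)CC/C=C(\C)CCC=C(C)C)CO1 | intermediate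
19 | rhopaloic acid B | C=C(C(=O)O)[C@H]1CC[C@@H](CC/C=C(\C)CC/C=C(\C)CCC=C(C)C)CO1 | target

## Step count and risks

Total steps: 12. Longest linear sequence: 10 (steps 1–4 and 7–12).

**Step 8.** The (Z)-vinylsilane ester may rearrange in part through a boat transition state, which would erode the anti C2/C3 relationship and with it the cis ring. In the Lewis-acid stage the acetal may transfer a methoxymethyl cation between molecules, or the allylsilane may be protodesilylated before the ring closes. The fallback sets out from 5 and comes back at 17. Ynone 5 is reduced with RuCl[(S,S)-TsDPEN](p-cymene) to (3S,6E,10E)-7,11,15-trimethyl-1-(trimethylsilyl)hexadeca-6,10,14-trien-1-yn-3-ol F1. NaAlH2(OCH2CH2OMe)2 converts it by trans-hydroalumination into (1E,3S)-vinylsilane alcohol F2. NaH and 3-bromo-1-(trimethylsilyl)propyne give the 3-(trimethylsilyl)prop-2-ynyl ether F3. n-BuLi at −78 °C triggers a [2,3]-Wittig rearrangement, which is anti-selective for (E)-allyl propargyl ethers and forms C2–C3. A quench with Me3SiCl in the same flask gives the anti β-(trimethylsilyloxy) allylsilane F4. After exchange of THF for CH2Cl2, CH2(OMe)2 and Me3SiOTf close the ring at C5–C6 to (2R,5R)-2-[(trimethylsilyl)ethynyl]-5,6-dihydro-2H-pyran F5. K2CO3 in MeOH gives the terminal alkyne F6, hydration catalysed by (Ph3P)AuNTf2 gives the dihydropyranyl methyl ketone F7, and H2 over RhCl(PPh3)3 saturates the ring alkene to reach 17.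

**Step 9.** The rhodium hydride may also reduce side-chain alkenes on long exposure, or move the ring double bond toward C2. The fallback sets out from 15 and comes back at 16. LiAlH4 reduces acid 15 to the homoallylic alcohol [(2R,5R)-5-substituted 5,6-dihydro-2H-pyran-2-yl]methanol F8. Hydrogenation with [Rh(nbd)(dppb)]BF4 is directed by the hydroxyl group to the ring alkene alone and gives the oxan-2-ylmethanol F9. Oxidation with TEMPO and PhI(OAc)2 in MeCN/H2O returns acid 16.

**Step 11.** Deprotonation at C2 instead of the methyl group would epimerise the α-oxy centre toward the more stable trans ring or give the regioisomeric triflate. The fallback sets out from 16 and comes back at 19, and it avoids a ketone enolate altogether. Acid 16 is coupled with N,O-dimethylhydroxylamine hydrochloride (carbodiimide) to the Weinreb amide F10. iBu2AlH at −78 °C gives the aldehyde F11. Dimethyl (1-diazo-2-oxopropyl)phosphonate with K2CO3 in MeOH gives the 2-ethynyloxane F12. Markovnikov hydroxycarbonylation with Pd(OAc)2, 2-pyridyldiphenylphosphine, CO, H2O and catalytic MeSO3H then gives 19.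

## Further compounds

F1 | step 8 | (3S,6E,10E)-7,11,15-trimethyl-1-(trimethylsilyl)hexadeca-6,10,14-trien-1-yn-3-ol | C[Si](C)(C)C#C[C@@H](O)CC/C=C(\C)CC/C=C(\C)CCC=C(C)C
F2 | step 8 | (1E,3S,6E,10E)-7,11,15-trimethyl-1-(trimethylsilyl)hexadeca-1,6,10,14-tetraen-3-ol | C[Si](C)(C)/C=C/[C@@H](O)CC/C=C(\C)CC/C=C(\C)CCC=C(C)C
F3 | step 8 | 3-(trimethylsilyl)prop-2-ynyl ether of F2 | C[Si](C)(C)C#CCO[C@H](/C=C/[Si](C)(C)C)CC/C=C(\C)CC/C=C(\C)CCC=C(C)C
F4 | step 8 | (3S,4R,5E,9E,13E)-10,14,18-trimethyl-1,4-bis(trimethylsilyl)-3-(trimethylsilyloxy)nonadeca-5,9,13,17-tetraen-1-yne (anti) | C[Si](C)(C)C#C[C@H](O[Si](C)(C)C)[C@H]([Si](C)(C)C)/C=C/CC/C=C(\C)CC/C=C(\C)CCC=C(C)C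
F5 | step 8 | (2R,5R)-5-[(3E,7E)-4,8,12-trimethyltrideca-3,7,11-trien-1-yl]-2-[(trimethylsilyl)ethynyl]-5,6-dihydro-2H-pyran | C[Si](C)(C)C#C[C@H]1C=C[C@@H](CC/C=C(\C)CC/C=C(\C)CCC=C(C)C)CO1
F6 | step 8 | (2R,5R)-2-ethynyl-5-[(3E,7E)-4,8,12-trimethyltrideca-3,7,11-trien-1-yl]-5,6-dihydro-2H-pyran | C#C[C@H]1C=C[C@@H](CC/C=C(\C)CC/C=C(\C)CCC=C(C)C)CO1
F7 | step 8 | 1-{(2R,5R)-5-[(3E,7E)-4,8,12-trimethyltrideca-3,7,11-trien-1-yl]-5,6-dihydro-2H-pyran-2-yl}ethan-1-one | CC(=O)[C@H]1C=C[C@@H](CC/C=C(\C)CC/C=C(\C)CCC=C(C)C)CO1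
F8 | step 9 | {(2R,5R)-5-[(3E,7E)-4,8,12-trimethyltrideca-3,7,11-trien-1-yl]-5,6-dihydro-2H-pyran-2-yl}methanol | OC[C@H]1C=C[C@@H](CC/C=C(\C)CC/C=C(\C)CCC=C(C)C)CO1
F9 | step 9 | {(2R,5R)-5-[(3E,7E)-4,8,12-trimethyltrideca-3,7,11-trien-1-yl]oxan-2-yl}methanol | OC[C@H]1CC[C@@H](CC/C=C(\C)CC/C=C(\C)CCC=C(C)C)CO1
F10 | step 11 | (2R,5R)-N-methoxy-N-methyl-5-[(3E,7E)-4,8,12-trimethyltrideca-3,7,11-trien-1-yl]oxane-2-carboxamide | CON(C)C(=O)[C@H]1CC[C@@H](CC/C=C(\C)CC/C=C(\C)CCC=C(C)C)CO1
F11 | step 11 | (2R,5R)-5-[(3E,7E)-4,8,12-trimethyltrideca-3,7,11-trien-1-yl]oxane-2-carbaldehyde | O=C[C@H]1CC[C@@H](CC/C=C(\C)CC/C=C(\C)CCC=C(C)C)CO1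
F12 | step 11 | (2R,5R)-2-ethynyl-5-[(3E,7E)-4,8,12-trimethyltrideca-3,7,11-trien-1-yl]oxane | C#C[C@H]1CC[C@@H](CC/C=C(\C)CC/C=C(\C)CCC=C(C)C)CO1
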